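**Retrosynthetic overview**

1. The target, a (1S,2R,5R,6S)-2,6-diaryl-3,7-dioxabicyclo[3.3.0]octan-1-ol, comes from its bis-silyl ether (aryl O–SiiPr3, C1 O–SiEt3) by fluoride.
2. Key disconnection: the C4–C5 and O3–C2 bonds of ring A (C1–C2–O3–C4–C5) and the O7–C6 and C8–H bonds of ring B (C5–C6–O7–C8–C1) are cut in one move, leading to formaldehyde, Et3SiH and an open-chain oxirane aldehyde. Rings form in the order oxirane, ring A, ring B.
3. Enabling feature: C1 (tertiary carbinol bridgehead) and C2 (benzylic ether carbon of ring A bearing the para-oxygenated aryl group) carry vicinal oxygens. They are therefore an opened aryl oxirane: its oxygen stays on C1 and C2 takes up the formaldehyde oxygen. C6 is a benzylic ether carbon with an electron-rich aryl group, the cation left when an (E)-styrene attacks O=CH2+.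
4. The oxirane aldehyde comes from a 2-styryl cinnamyl alcohol by Sharpless epoxidation (sets C1, the only stereocentre that the cascade keeps) and oxidation. The formyl group (C8 one oxidation level up) disarms the quaternary oxirane carbon and supplies the oxygen that closes ring B; the silane removes the extra oxidation level.
5. The dienol comes from vanillin by silylation, Z-selective bromo-olefination, Suzuki coupling with a styrylboronate and ester reduction.

Key step: step 8

Remark: locants of the bicyclic compounds follow 3,7-dioxabicyclo[3.3.0]octane numbering (C1 carbinol bridgehead, C2 guaiacyl-bearing carbon, O3, C4, C5 bridgehead CH, C6 veratryl-bearing carbon, O7, C8), and paraformaldehyde is taken to release monomeric formaldehyde under the silyl triflate.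

**Route**

Step 1
Reactants: 1 vanillin (4-hydroxy-3-methoxybenzaldehyde)
Product: 2 3-methoxy-4-[(triisopropylsilyl)oxy]benzaldehyde
Conditions: iPr3SiCl, imidazole, DMF, 23 °C
Reagents that add atoms: chlorotriisopropylsilane, CC(C)[Si](Cl)(C(C)C)C(C)C
Why: Imidazole-promoted O-silylation of the phenol gives a silyl ether that should survive aqueous base, hydride and low-temperature Lewis acid and keeps the ring electron-rich for step 8.

Step 2
Reactants: 2 3-methoxy-4-[(triisopropylsilyl)oxy]benzaldehyde; 3 ethyl (triphenyl-λ5-phosphanylidene)acetate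
Product: 5 ethyl (2Z)-2-bromo-3-{3-methoxy-4-[(triisopropylsilyl)oxy]phenyl}prop-2-enoate, via bromophosphorane 4 (not isolated)
Conditions: NBS added to 3 in CH2Cl2 at −20 °C; then 2, 40 °C
Reagents that add atoms: N-bromosuccinimide, O=C1CCC(=O)N1Br
Why: NBS brominates the stabilised ylide to bromophosphorane 4, and its Wittig reaction with the aldehyde should put the ester trans to the aryl group, as stabilised ylides do, which is the (Z)-bromoalkene.

Step 3
Reactants: 6 4-ethynyl-1,2-dimethoxybenzene
Product: 7 2-[(E)-2-(3,4-dimethoxyphenyl)ethenyl]-4,4,5,5-tetramethyl-1,3,2-dioxaborolane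
Conditions: pinacolborane, Cp2Zr(H)Cl (5 mol%), Et3N (10 mol%), neat, 60 °C
Reagents that add atoms: pinacolborane, [H]B1OC(C)(C)C(C)(C)O1
Why: Zirconocene-catalysed syn-hydroboration of the terminal alkyne should place boron on the terminal carbon and give the (E)-alkenylboronate.

Step 4
Reactants: 5 ethyl (2Z)-2-bromo-3-{3-methoxy-4-[(triisopropylsilyl)oxy]phenyl}prop-2-enoate; 7 2-[(E)-2-(3,4-dimethoxyphenyl)ethenyl]-4,4,5,5-tetramethyl-1,3,2-dioxaborolane
Product: 8 ethyl (2E,3E)-4-(3,4-dimethoxyphenyl)-2-({3-methoxy-4-[(triisopropylsilyl)oxy]phenyl}methylidene)but-3-enoate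
Conditions: Pd(PPh3)4 (5 mol%), K3PO4, 1,4-dioxane/H2O, 70 °C
Reagents that add atoms: none
Why: Suzuki–Miyaura coupling of the alkenyl bromide with the alkenylboronate proceeds with retention at both double bonds, so the styryl group should end cis to the aryl group and trans to nothing but hydrogen, giving the (2E,3E)-dienoate.

Step 5
Reactants: 8 ethyl (2E,3E)-4-(3,4-dimethoxyphenyl)-2-({3-methoxy-4-[(triisopropylsilyl)oxy]phenyl}methylidene)but-3-enoate
Product: 9 (2E,3E)-4-(3,4-dimethoxyphenyl)-2-({3-methoxy-4-[(triisopropylsilyl)oxy]phenyl}methylidene)but-3-en-1-ol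
Conditions: iBu2AlH, CH2Cl2, −78 °C
Reagents that add atoms: none
Why: 1,2-Reduction of the conjugated ester by iBu2AlH at low temperature should give the allylic alcohol and leave both double bonds and the silyl ether untouched.

Step 6
Reactants: 9 (2E,3E)-4-(3,4-dimethoxyphenyl)-2-({3-methoxy-4-[(triisopropylsilyl)oxy]phenyl}methylidene)but-3-en-1-ol
Product: 10 [(2S,3S)-2-[(E)-2-(3,4-dimethoxyphenyl)ethenyl]-3-{3-methoxy-4-[(triisopropylsilyl)oxy]phenyl}oxiran-2-yl]methanol
Conditions: Ti(OiPr)4 (10 mol%), L-(+)-diisopropyl tartrate (12 mol%), tBuOOH, 4 Å molecular sieves, CH2Cl2, −25 °C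
Reagents that add atoms: tert-butyl hydroperoxide, CC(C)(C)OO
Why: Katsuki–Sharpless asymmetric epoxidation oxidises only the alkene allylic to the hydroxyl group, and the L-(+)-tartrate catalyst should deliver oxygen to the face that gives the (2S,3S)-oxirane, as with (E)-2-methylcinnamyl alcohol, which fixes the future C1.

Step 7
Reactants: 10 [(2S,3S)-2-[(E)-2-(3,4-dimethoxyphenyl)ethenyl]-3-{3-methoxy-4-[(triisopropylsilyl)oxy]phenyl}oxiran-2-yl]methanol
Product: 11 (2R,3S)-2-[(E)-2-(3,4-dimethoxyphenyl)ethenyl]-3-{3-methoxy-4-[(triisopropylsilyl)oxy]phenyl}oxirane-2-carbaldehyde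
Conditions: Pr4N[RuO4] (5 mol%), N-methylmorpholine N-oxide, 4 Å molecular sieves, CH2Cl2, 0 °C
Reagents that add atoms: none
Why: Ley–Griffith oxidation under neutral conditions should take the primary alcohol to the aldehyde without touching the acid-sensitive oxirane, and the α-carbon is quaternary so nothing can epimerise (the descriptor at C2 changes only because the priorities change).

Step 8
Reactants: 11 (2R,3S)-2-[(E)-2-(3,4-dimethoxyphenyl)ethenyl]-3-{3-methoxy-4-[(triisopropylsilyl)oxy]phenyl}oxirane-2-carbaldehyde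
Product: 15 (1S,2R,5R,6S)-6-(3,4-dimethoxyphenyl)-2-{3-methoxy-4-[(triisopropylsilyl)oxy]phenyl}-1-[(triethylsilyl)oxy]-3,7-dioxabicyclo[3.3.0]octane, via oxocarbenium ion 12 (not isolated), via benzylic cation 13 (not isolated), via cyclic oxocarbenium ion 14 (not isolated)
Conditions: (CH2O)n, Et3SiOTf, 2,6-di-tert-butyl-4-methylpyridine, CH2Cl2, −78 to −40 °C; then Et3SiH, −78 to −20 °C
Reagents that add atoms: formaldehyde (from paraformaldehyde), C=O; triethylsilane, CC[SiH](CC)CC
Why: Proposed new method: Et3SiOTf silylates the oxirane oxygen of 11 and formaldehyde opens the benzylic C–O bond with inversion (charge at the quaternary carbon is disfavoured by its formyl group) to give the O-methylidene oxonium ion 12, which is the first half of the known Lewis acid-mediated conversion of oxiranes into 1,3-dioxolanes with carbonyl compounds, and the rest follows the known Prins bicyclization of alkoxymethyl oxocarbenium ions onto styrenes with an internal oxygen terminator. Ring A closes when the β-carbon of the (E)-styrene attacks the CH2=O+ carbon (5-exo-trig for the alkene, 5-endo for the oxocarbenium ion) to give the veratryl-stabilised benzylic cation 13, and ring B closes when the formyl oxygen captures that cation (5-exo-trig at the cationic carbon) to give oxocarbenium ion 14, which Et3SiH reduces to the C8 methylene with return of Et3SiOTf. C1 keeps the configuration set in step 6 because no bond to it breaks, and C2 is fixed by the inversion (if the benzylic centre ionises instead, the aryl group should still prefer the convex face cis to the silyloxy group). C5 is fixed by the cis ring fusion, because only the cation cis to the formyl group can be trapped and its epimer can return to 12 by retro-Prins fragmentation. C6 is fixed by anti addition of carbon and oxygen across the (E)-alkene, which places the veratryl group exo as in kinetically controlled benzylic-cation closures of furofurans. The step needs benzylic rather than allylic opening of the oxirane (secured by the α-formyl group and the para-silyloxy aryl group), capture by formaldehyde ahead of a Meinwald shift (excess CH2O at −78 °C), and five- rather than six-membered Prins closure (secured by the aryl group on the distal alkene carbon).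

Step 9
Reactants: 15 (1S,2R,5R,6S)-6-(3,4-dimethoxyphenyl)-2-{3-methoxy-4-[(triisopropylsilyl)oxy]phenyl}-1-[(triethylsilyl)oxy]-3,7-dioxabicyclo[3.3.0]octane
Product: 16 (1S,2R,5R,6S)-6-(3,4-dimethoxyphenyl)-2-(4-hydroxy-3-methoxyphenyl)-3,7-dioxabicyclo[3.3.0]octan-1-ol (target)
Conditions: Bu4NF, AcOH, THF, 0 to 23 °C
Reagents that add atoms: none
Why: Fluoride-mediated desilylation, buffered with acetic acid so that no free phenoxide persists to open the benzylic ether through a quinone methide, should remove the aryl and the tertiary silyl ether without touching a stereocentre.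

**Compound list**

1 | vanillin (4-hydroxy-3-methoxybenzaldehyde) | COc1cc(C=O)ccc1O | starting material
2 | 3-methoxy-4-[(triisopropylsilyl)oxy]benzaldehyde | COc1cc(C=O)ccc1O[Si](C(C)C)(C(C)C)C(C)C | intermediate
3 | ethyl (triphenyl-λ5-phosphanylidene)acetate | CCOC(=O)C=P(c1ccccc1)(c1ccccc1)c1ccccc1 | starting material
4 | ethyl bromo(triphenyl-λ5-phosphanylidene)acetate (not isolated) | CCOC(=O)C(Br)=P(c1ccccc1)(c1ccccc1)c1ccccc1 | intermediate
5 | ethyl (2Z)-2-bromo-3-{3-methoxy-4-[(triisopropylsilyl)oxy]phenyl}prop-2-enoate | CCOC(=O)/C(Br)=C/c1ccc(O[Si](C(C)C)(C(C)C)C(C)C)c(OC)c1 | intermediate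
6 | 4-ethynyl-1,2-dimethoxybenzene | COc1ccc(C#C)cc1OC | starting material
7 | 2-[(E)-2-(3,4-dimethoxyphenyl)ethenyl]-4,4,5,5-tetramethyl-1,3,2-dioxaborolane | COc1ccc(/C=C/B2OC(C)(C)C(C)(C)O2)cc1OC | intermediate
8 | ethyl (2E,3E)-4-(3,4-dimethoxyphenyl)-2-({3-methoxy-4-[(triisopropylsilyl)oxy]phenyl}methylidene)but-3-enoate | CCOC(=O)/C(=C/c1ccc(O[Si](C(C)C)(C(C)C)C(C)C)c(OC)c1)/C=C/c1ccc(OC)c(OC)c1 | intermediate
9 | (2E,3E)-4-(3,4-dimethoxyphenyl)-2-({3-methoxy-4-[(triisopropylsilyl)oxy]phenyl}methylidene)but-3-en-1-ol | OC/C(=C/c1ccc(O[Si](C(C)C)(C(C)C)C(C)C)c(OC)c1)/C=C/c1ccc(OC)c(OC)c1 | intermediate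
10 | [(2S,3S)-2-[(E)-2-(3,4-dimethoxyphenyl)ethenyl]-3-{3-methoxy-4-[(triisopropylsilyl)oxy]phenyl}oxiran-2-yl]methanol | OC[C@]1(/C=C/c2ccc(OC)c(OC)c2)O[C@H]1c1ccc(O[Si](C(C)C)(C(C)C)C(C)C)c(OC)c1 | intermediate
11 | (2R,3S)-2-[(E)-2-(3,4-dimethoxyphenyl)ethenyl]-3-{3-methoxy-4-[(triisopropylsilyl)oxy]phenyl}oxirane-2-carbaldehyde | O=C[C@]1(/C=C/c2ccc(OC)c(OC)c2)O[C@H]1c1ccc(O[Si](C(C)C)(C(C)C)C(C)C)c(OC)c1 | intermediate
12 | {(1R,2R,3E)-4-(3,4-dimethoxyphenyl)-2-formyl-1-{3-methoxy-4-[(triisopropylsilyl)oxy]phenyl}-2-[(triethylsilyl)oxy]but-3-en-1-yl}(methylidene)oxonium trifluoromethanesulfonate (not isolated) | C=[O+][C@H](c1ccc(O[Si](C(C)C)(C(C)C)C(C)C)c(OC)c1)[C@@](O[Si](CC)(CC)CC)(C=O)/C=C/c1ccc(OC)c(OC)c1.[O-]S(=O)(=O)C(F)(F)F | intermediate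
13 | (3,4-dimethoxyphenyl){(3S,4R,5R)-4-formyl-5-{3-methoxy-4-[(triisopropylsilyl)oxy]phenyl}-4-[(triethylsilyl)oxy]oxolan-3-yl}methylium trifluoromethanesulfonate (not isolated) | COc1cc([C@H]2OC[C@H]([CH+]c3ccc(OC)c(OC)c3)[C@]2(O[Si](CC)(CC)CC)C=O)ccc1O[Si](C(C)C)(C(C)C)C(C)C.[O-]S(=O)(=O)C(F)(F)F | intermediate
14 | (1R,2R,5R,6S)-6-(3,4-dimethoxyphenyl)-2-{3-methoxy-4-[(triisopropylsilyl)oxy]phenyl}-1-[(triethylsilyl)oxy]-3-oxa-7-oxoniabicyclo[3.3.0]oct-7-ene trifluoromethanesulfonate (not isolated) | COc1cc([C@H]2OC[C@@H]3[C@@H](c4ccc(OC)c(OC)c4)[O+]=C[C@]23O[Si](CC)(CC)CC)ccc1O[Si](C(C)C)(C(C)C)C(C)C.[O-]S(=O)(=O)C(F)(F)F | intermediate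
15 | (1S,2R,5R,6S)-6-(3,4-dimethoxyphenyl)-2-{3-methoxy-4-[(triisopropylsilyl)oxy]phenyl}-1-[(triethylsilyl)oxy]-3,7-dioxabicyclo[3.3.0]octane | COc1cc([C@H]2OC[C@@H]3[C@@H](c4ccc(OC)c(OC)c4)OC[C@]23O[Si](CC)(CC)CC)ccc1O[Si](C(C)C)(C(C)C)C(C)C | intermediate
16 | (1S,2R,5R,6S)-6-(3,4-dimethoxyphenyl)-2-(4-hydroxy-3-methoxyphenyl)-3,7-dioxabicyclo[3.3.0]octan-1-ol | COc1cc([C@H]2OC[C@@H]3[C@@H](c4ccc(OC)c(OC)c4)OC[C@]23O)ccc1O | target

**Step count and risks**

Total step count: 9. Longest linear sequence: 8 (steps 1, 2, 4, 5, 6, 7, 8, 9; step 3 is a side branch).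

Steps most likely to fail:

Step 8 (proposed new method). What may go wrong:
- migration of the formyl or styryl group to the opening benzylic centre (Meinwald-type 1,2-shift) faster than intermolecular capture by formaldehyde;
- electrophilic hydroxymethylation of the electron-rich rings;
- Friedel–Crafts closure of the benzylic cation onto the guaiacyl ring before the formyl oxygen is reduced in place.

The fallback uses known reaction types only; it sets out from epoxy alcohol 10 and comes back at 15. Ti(OiPr)4 and benzoic acid open the 2,3-epoxy alcohol at the benzylic C-3 with inversion to give the benzoate diol F1. tBuMe2SiCl and imidazole silylate the primary hydroxyl to give the silyl ether benzoate F2, and Et3SiOTf with 2,6-lutidine silylates the tertiary hydroxyl to give the bis-silyl ether benzoate F3. iBu2AlH removes the benzoate to give the secondary benzylic alcohol F4, which MeOCH2Cl and iPr2NEt convert into the methoxymethyl ether F5. SnCl4 in CH2Cl2 at −78 °C then ionises the acetal, and a Prins cyclization onto the styrene, ended by the silyl ether oxygen with loss of the tert-butyldimethylsilyl group, should give 15.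

Step 6. What may go wrong: the titanium Lewis acid opens the oxirane as it forms (solvolysis at its benzylic and allylic carbons), which costs yield and enantiomeric purity. The fallback sets out from dienol 9 and comes back at 11, so it replaces steps 6 and 7 together. MnO2 oxidises the allylic alcohol to the dienal F6. Aqueous H2O2 with a cinchona-derived primary amine salt (iminium-ion catalysis of the nucleophilic epoxidation of α-branched enals; the pseudoenantiomer that gives the (2R,3S)-oxirane is chosen) then epoxidises the enal double bond under non-acidic conditions to give 11.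

Step 4. What may go wrong: protodeboronation of 7, base-induced loss of the aryl silyl ether para to the acrylate, or Z/E isomerisation during the aqueous-base coupling. The fallback sets out from 5 and comes back at 8. Mizoroki–Heck alkenylation of commercial 3,4-dimethoxystyrene with bromide 5 (Pd(OAc)2, Bu4NCl, NaHCO3, DMF, 60 °C) should build the same (E)-styryl unit without a boron reagent or aqueous base, which also makes step 3 unnecessary; no new compound is made (F0).

**Further compounds**

F1 | step 8 | (1R,2S,3E)-4-(3,4-dimethoxyphenyl)-2-hydroxy-2-(hydroxymethyl)-1-{3-methoxy-4-[(triisopropylsilyl)oxy]phenyl}but-3-en-1-yl benzoate | O=C(O[C@H](c1ccc(O[Si](C(C)C)(C(C)C)C(C)C)c(OC)c1)[C@@](O)(CO)/C=C/c1ccc(OC)c(OC)c1)c1ccccc1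
F2 | step 8 | (1R,2S,3E)-2-({[tert-butyl(dimethyl)silyl]oxy}methyl)-4-(3,4-dimethoxyphenyl)-2-hydroxy-1-{3-methoxy-4-[(triisopropylsilyl)oxy]phenyl}but-3-en-1-yl benzoate | O=C(O[C@H](c1ccc(O[Si](C(C)C)(C(C)C)C(C)C)c(OC)c1)[C@@](O)(CO[Si](C)(C)C(C)(C)C)/C=C/c1ccc(OC)c(OC)c1)c1ccccc1
F3 | step 8 | (1R,2S,3E)-2-({[tert-butyl(dimethyl)silyl]oxy}methyl)-4-(3,4-dimethoxyphenyl)-1-{3-methoxy-4-[(triisopropylsilyl)oxy]phenyl}-2-[(triethylsilyl)oxy]but-3-en-1-yl benzoate | O=C(O[C@H](c1ccc(O[Si](C(C)C)(C(C)C)C(C)C)c(OC)c1)[C@@](O[Si](CC)(CC)CC)(CO[Si](C)(C)C(C)(C)C)/C=C/c1ccc(OC)c(OC)c1)c1ccccc1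
F4 | step 8 | (1R,2S,3E)-2-({[tert-butyl(dimethyl)silyl]oxy}methyl)-4-(3,4-dimethoxyphenyl)-1-{3-methoxy-4-[(triisopropylsilyl)oxy]phenyl}-2-[(triethylsilyl)oxy]but-3-en-1-ol | O[C@H](c1ccc(O[Si](C(C)C)(C(C)C)C(C)C)c(OC)c1)[C@@](O[Si](CC)(CC)CC)(CO[Si](C)(C)C(C)(C)C)/C=C/c1ccc(OC)c(OC)c1
F5 | step 8 | 4-[(1R,2S,3E)-2-({[tert-butyl(dimethyl)silyl]oxy}methyl)-4-(3,4-dimethoxyphenyl)-1-(methoxymethoxy)-2-[(triethylsilyl)oxy]but-3-en-1-yl]-2-methoxyphenyl triisopropylsilyl ether | COCO[C@H](c1ccc(O[Si](C(C)C)(C(C)C)C(C)C)c(OC)c1)[C@@](O[Si](CC)(CC)CC)(CO[Si](C)(C)C(C)(C)C)/C=C/c1ccc(OC)c(OC)c1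
F6 | step 6 | (2E,3E)-4-(3,4-dimethoxyphenyl)-2-({3-methoxy-4-[(triisopropylsilyl)oxy]phenyl}methylidene)but-3-enal | O=C/C(=C/c1ccc(O[Si](C(C)C)(C(C)C)C(C)C)c(OC)c1)/C=C/c1ccc(OC)c(OC)c1
F0 | step 4 | none | none
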